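Ring B (C5–C10) is disconnected at its most hindered bond, C9–C10. It is made from the cyclopentane C5–C6–C7–C8–C10 of a trans-hydrindane by a semipinacol 1,2-shift. The shift moves quaternary C10 from carbinol C8 to C9, which already carries the side chain. The step exploits the array oxygenated C8 / side-chain carbon C9 / quaternary C10 of ring B. One operation enlarges the ring, forges C9–C10 and unveils the C8 ketone from which the 8α-carbinol is made. The precursor, an 8,9-diol 9-mesylate, comes from (+)-podocarpic acid: its ring A supplies C4, C5 and C10, its arene is burnt off, and the residue is closed to a cyclopentanone.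

Key step: step 8

Remark: atom labels are those of the target (labdane numbering). C1–C7, C10 and C18–C20 of podocarpic acid keep their numbers, and its aromatic carbon bonded to C10 becomes C8. Podocarpic acid, the silylated iodopentyne, triphenylphosphine and O-acetylferulic acid are taken to be commercial.

Step 1
Reactants: 1 (+)-podocarpic acid
Product: 2 methyl podocarpate
Conditions: MeI, KHCO3, DMF, rt
Reagents that add atoms: iodomethane CI
Why: SN2 alkylation of the carboxylate on iodomethane avoids attack at the hindered axial C19 carbonyl, hydrogen carbonate is too weak to deprotonate the phenol, and no stereocentre is involved.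

Step 2
Reactants: 2 methyl podocarpate
Product: 3 ring-A diacid monoester (CO2H on C10 is the future C8; CH2CH2CO2H on C5; 4β-CO2Me)
Conditions: RuCl3 (5 mol %), NaIO4 (excess), MeCN/EtOAc/H2O, rt
Reagents that add atoms: sodium periodate [Na+].[O-]I(=O)(=O)=O; water O
Why: RuO4-catalysed oxidative degradation of an electron-rich arene consumes the phenol ring down to its two alkyl-bearing carbons, which remain as the carboxyl groups on C10 and C7, while C4, C5, C10 and the ester are inert.

Step 3
Reactants: 3 ring-A diacid monoester
Product: 4 trans-hydrindanone ester (five-membered ring C5–C6–C7–C8–C10 with C8=O)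
Conditions: Ac2O, NaOAc (cat.), reflux; concentrate; neat, 240 °C
Reagents that add atoms: none
Why: In this Blanc cyclisation (ketonic decarboxylation of a 1,6-diacid via its mixed anhydrides) C7, the only enolisable position, acylates the activated carboxyl carbon on C10 and the β-keto acid loses CO2; the unactivated C19 methyl ester stays out and the trans fusion follows from the fixed diequatorial C5 and C10 substituents.

Step 4
Reactants: 5 (5-iodopent-1-yn-1-yl)trimethylsilane; 6 triphenylphosphine
Product: 7 [5-(trimethylsilyl)pent-4-yn-1-yl]triphenylphosphonium iodide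
Conditions: MeCN, reflux
Reagents that add atoms: none
Why: SN2 quaternisation of triphenylphosphine by the primary iodide gives the Wittig salt.

Step 5
Reactants: 7 phosphonium iodide; 4 trans-hydrindanone ester
Product: 9 (Z)-C8=C9 alkylidene hydrindane ester, via phosphorus ylide 8 (not isolated)
Conditions: NaHMDS, THF, 0 °C; then 4, reflux
Reagents that add atoms: none
Why: In this Wittig olefination with a non-stabilised ylide, kinetic oxaphosphetane formation on a cyclopentanone flanked by a quaternary carbon should place the ylide substituent cis to the larger α-carbon C10 (Z olefin), and the silyl cap keeps the acetylenic C–H away from the base.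

Step 6
Reactants: 9 (Z)-alkylidene hydrindane ester
Product: 10 (8R,9S)-8α,9-diol
Conditions: OsO4 (5 mol %), NMO, acetone/H2O, rt to 40 °C
Reagents that add atoms: N-methylmorpholine N-oxide C[N+]1([O-])CCOCC1; water O
Why: Catalytic syn-dihydroxylation from the α face, opposite the β-methyl on C10, turns the Z geometry into the (8R,9S) relative configuration that later aligns C10 for migration; the silyl alkyne is inert.

Step 7
Reactants: 10 (8R,9S)-8α,9-diol
Product: 11 (8R,9S)-8α-hydroxy 9-mesylate
Conditions: MsCl, Et3N, CH2Cl2, −20 to 0 °C
Reagents that add atoms: methanesulfonyl chloride CS(=O)(=O)Cl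
Why: Chemoselective sulfonylation takes the secondary C9–OH, the tertiary C8–OH next to quaternary C10 is too hindered, and both stereocentres are retained.

Step 8
Reactants: 11 (8R,9S)-8α-hydroxy 9-mesylate
Product: 13 methyl 8-oxo-15,16,17-trinorlabd-13-yn-19-oate (9R; side chain equatorial), via 9-epi silyl ketone 12 (not isolated)
Conditions: Et2AlCl (3 equiv), CH2Cl2, −78 to 0 °C; 1 M HCl work-up; crude product, K2CO3 (cat.), MeOH, rt
Reagents that add atoms: none
Why: Et2AlCl converts the C8–OH into an aluminium alkoxide and assists ionisation of the C9 mesylate, and the C8–C10 σ-bond, held antiperiplanar to C9–O, migrates in concert while C8 becomes the carbonyl carbon (semipinacol mechanism). The closest known reaction type is the pinacol-type rearrangement of 1,2-diol monosulfonates, the classical olefination/dihydroxylation/sulfonate sequence for one-carbon enlargement of cyclic ketones. No new ring is closed: the cyclopentane C5–C6–C7–C8–C10 is enlarged to the cyclohexanone C5–C6–C7–C8–C9–C10 by insertion of C9 between C8 and C10, so ring B appears as the second chair of a trans-decalin. C9 is formed with inversion as the 9S epimer 12 (axial chain) and, being α to the new ketone, is equilibrated by K2CO3/MeOH to the equatorial 9R epimer under control of the rigid trans-decalin, while the same methanolysis removes the silyl cap. The step needs migration of C10 rather than C7 and rearrangement rather than oxirane closure: C10 is the fully substituted and therefore better migrating carbon, and in the syn-diol from the Z olefin only the rotamer with the mesylate anti to C10 puts the small H9 into the crowded sector between C7 and C10, whereas the rotamer for a C7 shift would put the side chain there. Oxirane closure is held back because the oxygen is tied up as a weakly nucleophilic aluminium alkoxide instead of a free alkoxide.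

Step 9
Reactants: 13 methyl 8-oxo-15,16,17-trinorlabd-13-yn-19-oate
Product: 14 methyl 15,16-dinorlabd-8(17)-en-13-yn-19-oate
Conditions: Ph3PCH3Br, KOt-Bu, THF, rt to 60 °C
Reagents that add atoms: methyltriphenylphosphonium bromide C[P+](c1ccccc1)(c1ccccc1)c1ccccc1.[Br-]
Why: Wittig methylenation brings in C17; the hindered ester is untouched, and any enolisation at C9 returns the favoured equatorial epimer, which is then locked.

Step 10
Reactants: 14 methyl 15,16-dinorlabd-8(17)-en-13-yn-19-oate
Product: 15 methyl 8α,17-epoxy-15,16-dinorlabd-13-yn-19-oate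
Conditions: mCPBA, CH2Cl2, 0 °C
Reagents that add atoms: 3-chloroperbenzoic acid OOC(=O)c1cccc(Cl)c1
Why: Prilezhaev epoxidation should come from the α face because the axial C10 methyl screens the β face of C8=C17; this sets C8 (O α, C17 β), and the terminal alkyne is far less nucleophilic.

Step 11
Reactants: 15 methyl 8α,17-epoxy-15,16-dinorlabd-13-yn-19-oate
Product: 16 15,16-dinorlabd-13-yne-8α,19-diol
Conditions: LiAlH4, THF, 0 °C to reflux; aq. NaOH work-up
Reagents that add atoms: none
Why: Hydride opens the oxirane by SN2 at the unhindered C17, giving the 8α-carbinol with the 8β-methyl and retention at C8, and reduces the axial ester to the C19 primary alcohol in the same operation; the isolated alkyne is not reduced.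

Step 12
Reactants: 16 15,16-dinorlabd-13-yne-8α,19-diol
Product: 17 labda-13(16),14-diene-8α,19-diol
Conditions: ethylene (1 atm), (H2IMes)(PCy3)Cl2Ru=CHPh (5 mol %), CH2Cl2, 40 °C
Reagents that add atoms: ethylene C=C
Why: Ene–yne cross metathesis of a terminal alkyne with ethylene gives the 2-substituted 1,3-butadiene (C16 and C15 from ethylene) regiospecifically and tolerates free hydroxyl groups.

Step 13
Reactants: 17 labda-13(16),14-diene-8α,19-diol; 18 (E)-4-acetoxy-3-methoxycinnamic acid
Product: 19 8α-hydroxylabda-13(16),14-dien-19-yl (E)-4-acetoxy-3-methoxycinnamate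
Conditions: DCC, DMAP (cat.), CH2Cl2, rt
Reagents that add atoms: none
Why: Steglich esterification acylates only the primary C19–OH, the tertiary C8–OH is inert, and the E olefin is carried in with 18.

Step 14
Reactants: 19 8α-hydroxylabda-13(16),14-dien-19-yl (E)-4-acetoxy-3-methoxycinnamate
Product: 20 8α-hydroxylabda-13(16),14-dien-19-yl (E)-ferulate (target)
Conditions: K2CO3 (cat.), MeOH, 0 °C
Reagents that add atoms: none
Why: Base-catalysed methanolysis cleaves the aryl acetate, which is far more electrophilic than the conjugated ester of the neopentyl C19 alcohol; no stereocentre or olefin is affected.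

Compound list
1 | (+)-podocarpic acid (12-hydroxypodocarpa-8,11,13-trien-19-oic acid; 4α-CH3, 4β-CO2H, 5α-H, 10β-CH3) | Oc1ccc2c(c1)[C@@]1(C)CCC[C@](C)(C(=O)O)[C@@H]1CC2 | starting material
2 | methyl podocarpate | Oc1ccc2c(c1)[C@@]1(C)CCC[C@](C)(C(=O)OC)[C@@H]1CC2 | intermediate
3 | (1S,2R,3S)-2-(2-carboxyethyl)-3-(methoxycarbonyl)-1,3-dimethylcyclohexane-1-carboxylic acid | OC(=O)[C@@]1(C)CCC[C@](C)(C(=O)OC)[C@@H]1CCC(=O)O | intermediate
4 | methyl (3aR,4S,7aS)-4,7a-dimethyl-1-oxooctahydro-1H-indene-4-carboxylate (trans-fused; C8=O) | O=C1[C@@]2(C)CCC[C@](C)(C(=O)OC)[C@@H]2CC1 | intermediate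
5 | (5-iodopent-1-yn-1-yl)trimethylsilane | C[Si](C)(C)C#CCCCI | starting material
6 | triphenylphosphine | c1ccc(cc1)P(c1ccccc1)c1ccccc1 | starting material
7 | [5-(trimethylsilyl)pent-4-yn-1-yl]triphenylphosphonium iodide | C[Si](C)(C)C#CCCC[P+](c1ccccc1)(c1ccccc1)c1ccccc1.[I-] | intermediate
8 | [5-(trimethylsilyl)pent-4-yn-1-ylidene]triphenylphosphorane (not isolated) | C[Si](C)(C)C#CCCC=P(c1ccccc1)(c1ccccc1)c1ccccc1 | intermediate
9 | (Z)-alkylidene hydrindane ester: 4 with C8=C9H–CH2CH2C≡C–SiMe3 in place of C8=O, chain cis to C10 | C[Si](C)(C)C#CCC/C=C1\[C@@]2(C)CCC[C@](C)(C(=O)OC)[C@@H]2CC1 | intermediate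
10 | (8R,9S)-diol: 8α-OH on the hydrindane, 9-OH on the exocyclic carbon | C[Si](C)(C)C#CCC[C@H](O)[C@]1(O)[C@@]2(C)CCC[C@](C)(C(=O)OC)[C@@H]2CC1 | intermediate
11 | (8R,9S)-8α-hydroxy 9-methanesulfonate | C[Si](C)(C)C#CCC[C@H](OS(C)(=O)=O)[C@]1(O)[C@@]2(C)CCC[C@](C)(C(=O)OC)[C@@H]2CC1 | intermediate
12 | methyl (9S)-8-oxo-14-(trimethylsilyl)-15,16,17-trinorlabd-13-yn-19-oate (9-epi, axial chain; not isolated) | C[Si](C)(C)C#CCC[C@H]1[C@@]2(C)CCC[C@](C)(C(=O)OC)[C@@H]2CCC1=O | intermediate
13 | methyl 8-oxo-15,16,17-trinorlabd-13-yn-19-oate (9R, 9α-H) | C#CCC[C@@H]1[C@@]2(C)CCC[C@](C)(C(=O)OC)[C@@H]2CCC1=O | intermediate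
14 | methyl 15,16-dinorlabd-8(17)-en-13-yn-19-oate | C#CCC[C@@H]1[C@@]2(C)CCC[C@](C)(C(=O)OC)[C@@H]2CCC1=C | intermediate
15 | methyl 8α,17-epoxy-15,16-dinorlabd-13-yn-19-oate | C#CCC[C@@H]1[C@@]2(C)CCC[C@](C)(C(=O)OC)[C@@H]2CC[C@]13CO3 | intermediate
16 | 15,16-dinorlabd-13-yne-8α,19-diol | C#CCC[C@@H]1[C@@]2(C)CCC[C@](C)(CO)[C@@H]2CC[C@@]1(C)O | intermediate
17 | labda-13(16),14-diene-8α,19-diol | C=CC(=C)CC[C@@H]1[C@@]2(C)CCC[C@](C)(CO)[C@@H]2CC[C@@]1(C)O | intermediate
18 | (E)-4-acetoxy-3-methoxycinnamic acid (O-acetylferulic acid) | CC(=O)Oc1ccc(/C=C/C(=O)O)cc1OC | starting material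
19 | 8α-hydroxylabda-13(16),14-dien-19-yl (E)-4-acetoxy-3-methoxycinnamate | C=CC(=C)CC[C@@H]1[C@@]2(C)CCC[C@](C)(COC(=O)/C=C/c3ccc(OC(C)=O)c(OC)c3)[C@@H]2CC[C@@]1(C)O | intermediate
20 | 8α-hydroxylabda-13(16),14-dien-19-yl (E)-ferulate | C=CC(=C)CC[C@@H]1[C@@]2(C)CCC[C@](C)(COC(=O)/C=C/c3ccc(O)c(OC)c3)[C@@H]2CC[C@@]1(C)O | target

Total step count: 14. Longest linear sequence: 13 (steps 1–3 and 5–14).

Steps most likely to fail

Step 8. The C7 methylene may shift instead of C10. Alternatively the C8 oxygen may displace the mesylate, and the resulting oxirane may reopen with a hydride shift. The fallback keeps the ring enlargement but runs it as an equilibrating acyloin rearrangement, and it sets out from diol 10.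
- Swern oxidation of the secondary alcohol should give the 8α-hydroxy-9-ketone F1.
- KOH in MeOH should then drive the α-ketol rearrangement, in which hydrindane ketols of this type enlarge by shift of the quaternary carbon. This should give the 9-hydroxy-8-ketone F2, with loss of the silyl cap in the same pot.
- SmI2 in THF/HMPA with t-BuOH removes the α-hydroxyl group reductively, and brief K2CO3/MeOH equilibration of C9 brings the sequence back to 13.

Step 3. Oligomeric anhydride formation and charring may outrun ketonisation at the temperature needed. The fallback replaces the thermal process by an anionic acylation and sets out from 3.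
- Fischer esterification (MeOH, H2SO4) should touch only the unhindered chain acid and give the half ester F3.
- Oxalyl chloride converts the remaining tertiary acid into the acid chloride F4.
- LiHMDS at −78 °C closes the ring by Dieckmann-type C-acylation of the C7 ester enolate to give the β-keto ester F5.
- HCl/AcOH at reflux hydrolyses and decarboxylates it, which comes back to 4.

Step 13. Acyl transfer to the neopentyl, axial C19–OH may be slow, so that O-to-N acyl migration in the activated acid consumes 18 and long reaction times invite Diels–Alder dimerisation of the diene. The fallback builds the ferulate on the alcohol and sets out from 17.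
- Meldrum's acid in toluene at 100 °C, reacting through the small and very reactive acylketene, should give the C19 malonate half ester F6.
- Knoevenagel–Doebner condensation with vanillin (pyridine, piperidine, 60 °C) forms the E-cinnamate with decarboxylation. This comes back directly to 20 and bypasses 19.

Further compounds
F1 | step 8 | 8α-hydroxy-9-ketone of the hydrindane series | C[Si](C)(C)C#CCCC(=O)[C@]1(O)[C@@]2(C)CCC[C@](C)(C(=O)OC)[C@@H]2CC1
F2 | step 8 | methyl 9-hydroxy-8-oxo-15,16,17-trinorlabd-13-yn-19-oate (C9 configuration left open, removed in the next operation) | C#CCCC1(O)[C@@]2(C)CCC[C@](C)(C(=O)OC)[C@@H]2CCC1=O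
F3 | step 3 | half ester: 3 with the chain acid as methyl ester and the C10 carboxyl free | OC(=O)[C@@]1(C)CCC[C@](C)(C(=O)OC)[C@@H]1CCC(=O)OC
F4 | step 3 | acid chloride of F3 | ClC(=O)[C@@]1(C)CCC[C@](C)(C(=O)OC)[C@@H]1CCC(=O)OC
F5 | step 3 | 7-methoxycarbonyl derivative of 4 (β-keto ester, C7 epimers and enol) | O=C1[C@@]2(C)CCC[C@](C)(C(=O)OC)[C@@H]2CC1C(=O)OC
F6 | step 13 | 8α-hydroxylabda-13(16),14-dien-19-yl hydrogen malonate | C=CC(=C)CC[C@@H]1[C@@]2(C)CCC[C@](C)(COC(=O)CC(=O)O)[C@@H]2CC[C@@]1(C)O
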